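**Retrosynthetic overview**

- The plan rests on ring B (C1'–C6'): it is bonded through C1' to C2 of the pyranone ring C and carries its hydroxyls at C2' and C4', ortho and para to that bond. This is the imprint of a 1,1,3-trioxygenated butadiene laid across an ethynyl group on C2.
- Key disconnection, C1'–C2' and C5'–C6': Diels–Alder reaction of 1-methoxy-1,3-bis(trimethylsilyloxy)butadiene (from methyl acetoacetate) with a 2-ethynyl-7-methoxy-3-prenylchromone whose O5 is protected, then hydrolytic aromatisation with loss of methanol.
- Ethynyl from 2-CHO (Colvin homologation), from 2-CH2OH, from the chromone-2-carboxylate. Ring C comes from Claisen condensation of the aryl homoprenyl ketone with diethyl oxalate and cyclodehydration.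
- The ketone comes from 2,4,6-trihydroxyacetophenone by 4-O-methylation, mono-O-allylation and C-prenylation of the dianion. Ring order: A (bought), then C, then B; the O5 allyl group is removed last with zerovalent palladium.

Key step: step 10

Remark: O5 is carried as an allyl ether because it must survive two enolate steps, carbonate or alkoxide media and a hot cycloaddition, and it can be removed without acid; the alkene geometry of the silyl enol ether and of the ketene acetal in the diene is of no consequence.

**Route**

Step 1
Reactants: 1 2,4,6-trihydroxyacetophenone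
Product: 2 2,6-dihydroxy-4-methoxyacetophenone
Conditions: Me2SO4 (1.0 equiv), K2CO3 (1.0 equiv), acetone, reflux
Reagents that add atoms: dimethyl sulfate, COS(=O)(=O)OC
Why: Williamson O-methylation; the 4-hydroxyl is the only one not hydrogen-bonded to the acetyl carbonyl and is the most acidic, so one equivalent of base and electrophile should methylate it selectively.

Step 2
Reactants: 2 2,6-dihydroxy-4-methoxyacetophenone
Product: 3 1-[2-hydroxy-4-methoxy-6-(prop-2-enyloxy)phenyl]ethanone
Conditions: allyl bromide (1.05 equiv), K2CO3 (1.1 equiv), acetone, reflux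
Reagents that add atoms: allyl bromide, C=CCBr
Why: Williamson etherification of one of two equivalent hydroxyls; after the first alkylation the remaining ortho hydroxyl is locked in a hydrogen bond to the carbonyl, so the reaction should stop at the monoallyl ether.

Step 3
Reactants: 3 1-[2-hydroxy-4-methoxy-6-(prop-2-enyloxy)phenyl]ethanone; 4 prenyl bromide (1-bromo-3-methylbut-2-ene)
Product: 5 1-[2-hydroxy-4-methoxy-6-(prop-2-enyloxy)phenyl]-5-methylhex-4-en-1-one
Conditions: LiN(iPr)2 (2.2 equiv), THF, −78 °C; then 4 (1.0 equiv), −78 to 0 °C; aq. NH4Cl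
Reagents that add atoms: none
Why: C-alkylation of the phenoxide–enolate dianion of an o-hydroxyaryl methyl ketone; the enolate carbon is far more nucleophilic than the chelated lithium phenoxide and should react by SN2 at the primary allylic bromide.

Step 4
Reactants: 5 1-[2-hydroxy-4-methoxy-6-(prop-2-enyloxy)phenyl]-5-methylhex-4-en-1-one; 6 diethyl oxalate
Product: 8 ethyl 7-methoxy-3-(3-methylbut-2-enyl)-4-oxo-5-(prop-2-enyloxy)-4H-chromene-2-carboxylate, via 2-hydroxychromanone hemiketal 7 (not isolated)
Conditions: LiN(SiMe3)2 (3.2 equiv), THF, −78 °C; 6 (1.5 equiv), −78 °C to rt; AcOH quench, evaporation; then AcOH (LiOAc-buffered), 90 °C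
Reagents that add atoms: none
Why: Claisen condensation of the ketone enolate with diethyl oxalate followed by cyclodehydration of hemiketal 7 is the classical chromone-2-carboxylate synthesis, and dehydration in buffered acetic acid without mineral acid should spare the prenyl alkene while erasing the two transient stereocentres of 7.

Step 5
Reactants: 8 ethyl 7-methoxy-3-(3-methylbut-2-enyl)-4-oxo-5-(prop-2-enyloxy)-4H-chromene-2-carboxylate
Product: 9 2-(hydroxymethyl)-7-methoxy-3-(3-methylbut-2-enyl)-5-(prop-2-enyloxy)chromen-4-one
Conditions: NaBH4 (1.5 equiv), MeOH–THF, 0 °C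
Reagents that add atoms: none
Why: hydride reduction of an activated ester; the C2 ester of a chromone is reduced by NaBH4 in methanol, while the vinylogous-ester C4 carbonyl and the fully substituted C2=C3 bond should be left alone.

Step 6
Reactants: 9 2-(hydroxymethyl)-7-methoxy-3-(3-methylbut-2-enyl)-5-(prop-2-enyloxy)chromen-4-one
Product: 10 7-methoxy-3-(3-methylbut-2-enyl)-4-oxo-5-(prop-2-enyloxy)-4H-chromene-2-carbaldehyde
Conditions: Dess–Martin periodinane (1.2 equiv), CH2Cl2, 0 °C to rt
Reagents that add atoms: none
Why: Dess–Martin oxidation of a primary alcohol stops at the aldehyde and tolerates the prenyl and allyl alkenes.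

Step 7
Reactants: 10 7-methoxy-3-(3-methylbut-2-enyl)-4-oxo-5-(prop-2-enyloxy)-4H-chromene-2-carbaldehyde
Product: 11 2-ethynyl-7-methoxy-3-(3-methylbut-2-enyl)-5-(prop-2-enyloxy)chromen-4-one
Conditions: Me3SiCHN2 (1.2 equiv), LiN(iPr)2 (1.2 equiv), THF, −78 °C; then 10, −78 °C to rt; aq. NH4Cl
Reagents that add atoms: trimethylsilyldiazomethane, C[Si](C)(C)C=[N+]=[N-]
Why: Colvin rearrangement, the aprotic lithio(trimethylsilyl)diazomethane variant of the Seyferth–Gilbert homologation (addition to the aldehyde, loss of silanolate and N2, 1,2-hydrogen shift of the alkylidene carbene), chosen because no alcohol or alkoxide is present that could add to the electrophilic alkyne terminus.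

Step 8
Reactants: 12 methyl acetoacetate
Product: 13 methyl 3-(trimethylsilyloxy)but-2-enoate (E/Z mixture)
Conditions: Me3SiCl (1.2 equiv), Et3N (1.3 equiv), hexane, rt
Reagents that add atoms: chlorotrimethylsilane, C[Si](C)(C)Cl
Why: O-silylation of the enol of a β-keto ester, the standard first stage of the preparation of this diene.

Step 9
Reactants: 13 methyl 3-(trimethylsilyloxy)but-2-enoate
Product: 14 1-methoxy-1,3-bis(trimethylsilyloxy)buta-1,3-diene
Conditions: LiN(iPr)2 (1.1 equiv), THF, −78 °C; Me3SiCl (1.2 equiv), −78 °C to rt; distillation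
Reagents that add atoms: chlorotrimethylsilane, C[Si](C)(C)Cl
Why: γ-deprotonation of the silyl enol ether to the ester dienolate and O-silylation give the silyl ketene acetal diene (standard preparation of Chan's diene).

Step 10
Reactants: 11 2-ethynyl-7-methoxy-3-(3-methylbut-2-enyl)-5-(prop-2-enyloxy)chromen-4-one; 14 1-methoxy-1,3-bis(trimethylsilyloxy)buta-1,3-diene
Product: 16 2-(2,4-dihydroxyphenyl)-7-methoxy-3-(3-methylbut-2-enyl)-5-(prop-2-enyloxy)chromen-4-one, via silyl methyl ketal cycloadduct 15 (not isolated)
Conditions: 14 (3 equiv), PhMe (1 M), 90 °C, sealed tube; cool; then K2CO3 (0.2 equiv), MeOH, 0 °C to rt; pH 7 buffer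
Reagents that add atoms: none
Why: Proposed new method: the C2 ethynyl group is conjugated through C2=C3 with the C4 carbonyl, so it behaves as a vinylogous ynone whose terminal carbon carries the largest LUMO coefficient; the CH2 terminus of the electron-rich diene 14 should bond there first (C5'–C6') in a strongly asynchronous normal-demand [4+2] cycloaddition and the ketene acetal carbon then closes onto the internal alkyne carbon (C1'–C2'), the closest known reaction type being the Diels–Alder/aromatisation of 1,1,3-trioxygenated butadienes with acetylenic ketones and esters and of oxygenated dienes with electron-poor arylacetylenes to give biaryl phenols. Ring B is closed as a six-membered carbocycle by this intermolecular [4+2] event, and the only stereocentre formed, the ketal carbon of 15, is erased on aromatisation, so none has to be controlled. The step needs regioselectivity (ketene acetal carbon next to C1', hence oxygen at C2' and C4') and site selectivity; the first follows from the matched polarisation of diene and alkyne, the second from the fact that the tetrasubstituted C2=C3 bond and the isolated prenyl and allyl alkenes are far weaker dienophiles than the conjugated alkyne. Aromatisation is done by base-catalysed methanolysis in the same flask: loss of the silyl groups turns the C2' ketal into a hemiketal that can only expel methanol and the C4' enol ether into a ketone, and the resulting cyclohexenedione tautomerises to the resorcinol, so that the C2' oxygen is kept as a hydroxyl.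

Step 11
Reactants: 16 2-(2,4-dihydroxyphenyl)-7-methoxy-3-(3-methylbut-2-enyl)-5-(prop-2-enyloxy)chromen-4-one
Product: 17 2-(2,4-dihydroxyphenyl)-5-hydroxy-7-methoxy-3-(3-methylbut-2-enyl)chromen-4-one (target)
Conditions: Pd(PPh3)4 (5 mol %), morpholine (10 equiv), THF, rt, argon
Reagents that add atoms: none
Why: Tsuji–Trost deallylation; zerovalent palladium ionises the aryl allyl ether to a π-allyl complex that morpholine traps, under neutral acid-free conditions that should leave the prenyl group and the free phenols untouched.

**Compound list**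

1 | 2,4,6-trihydroxyacetophenone | CC(=O)c1c(O)cc(O)cc1O | starting material
2 | 2,6-dihydroxy-4-methoxyacetophenone | CC(=O)c1c(O)cc(OC)cc1O | intermediate
3 | 1-[2-hydroxy-4-methoxy-6-(prop-2-enyloxy)phenyl]ethanone | CC(=O)c1c(O)cc(OC)cc1OCC=C | intermediate
4 | prenyl bromide (1-bromo-3-methylbut-2-ene) | CC(C)=CCBr | starting material
5 | 1-[2-hydroxy-4-methoxy-6-(prop-2-enyloxy)phenyl]-5-methylhex-4-en-1-one | CC(C)=CCCC(=O)c1c(O)cc(OC)cc1OCC=C | intermediate
6 | diethyl oxalate | CCOC(=O)C(=O)OCC | starting material
7 | ethyl 2-hydroxy-7-methoxy-3-(3-methylbut-2-enyl)-4-oxo-5-(prop-2-enyloxy)chromane-2-carboxylate (diastereomer mixture, in equilibrium with the open diketo ester) | CCOC(=O)C1(O)Oc2cc(OC)cc(OCC=C)c2C(=O)C1CC=C(C)C | intermediate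
8 | ethyl 7-methoxy-3-(3-methylbut-2-enyl)-4-oxo-5-(prop-2-enyloxy)-4H-chromene-2-carboxylate | CCOC(=O)c1oc2cc(OC)cc(OCC=C)c2c(=O)c1CC=C(C)C | intermediate
9 | 2-(hydroxymethyl)-7-methoxy-3-(3-methylbut-2-enyl)-5-(prop-2-enyloxy)chromen-4-one | OCc1oc2cc(OC)cc(OCC=C)c2c(=O)c1CC=C(C)C | intermediate
10 | 7-methoxy-3-(3-methylbut-2-enyl)-4-oxo-5-(prop-2-enyloxy)-4H-chromene-2-carbaldehyde | O=Cc1oc2cc(OC)cc(OCC=C)c2c(=O)c1CC=C(C)C | intermediate
11 | 2-ethynyl-7-methoxy-3-(3-methylbut-2-enyl)-5-(prop-2-enyloxy)chromen-4-one | C#Cc1oc2cc(OC)cc(OCC=C)c2c(=O)c1CC=C(C)C | intermediate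
12 | methyl acetoacetate | COC(=O)CC(C)=O | starting material
13 | methyl 3-(trimethylsilyloxy)but-2-enoate (E/Z mixture) | COC(=O)C=C(C)O[Si](C)(C)C | intermediate
14 | 1-methoxy-1,3-bis(trimethylsilyloxy)buta-1,3-diene | COC(O[Si](C)(C)C)=CC(=C)O[Si](C)(C)C | intermediate
15 | 2-[6-methoxy-4,6-bis(trimethylsilyloxy)cyclohexa-1,4-dien-1-yl]-7-methoxy-3-(3-methylbut-2-enyl)-5-(prop-2-enyloxy)chromen-4-one (racemic at the ketal carbon) | COc1cc(OCC=C)c2c(=O)c(CC=C(C)C)c(C3=CCC(O[Si](C)(C)C)=CC3(OC)O[Si](C)(C)C)oc2c1 | intermediate
16 | 2-(2,4-dihydroxyphenyl)-7-methoxy-3-(3-methylbut-2-enyl)-5-(prop-2-enyloxy)chromen-4-one | COc1cc(OCC=C)c2c(=O)c(CC=C(C)C)c(-c3ccc(O)cc3O)oc2c1 | intermediate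
17 | 2-(2,4-dihydroxyphenyl)-5-hydroxy-7-methoxy-3-(3-methylbut-2-enyl)chromen-4-one | COc1cc(O)c2c(=O)c(CC=C(C)C)c(-c3ccc(O)cc3O)oc2c1 | target

**Step count**

Total: 11 steps. Longest linear sequence: 9 steps (steps 1–7, 10 and 11); steps 8 and 9 make the diene.

**Steps most likely to fail**

1. Step 10 (the step labelled as a proposed new method). Two processes threaten it.
   - The alkyne is activated only vinylogously, so thermal decay of the diene (silyl migration, hydrolysis) may outrun cycloaddition.
   - Cycloadduct 15 may aromatise in the hot solution by loss of trimethylsilanol before methanolysis, which would fix a methyl ether on O2'.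

   Fallback (known chemistry, from 5, back at 17): ring B is brought in as a benzoyl unit and ring C is closed around it.
   - 2,4-Dihydroxybenzoic acid is allylated three times (allyl bromide, K2CO3, DMF) to prop-2-enyl 2,4-bis(prop-2-enyloxy)benzoate F1.
   - F1 is saponified (LiOH, THF–H2O) to 2,4-bis(prop-2-enyloxy)benzoic acid F2, which oxalyl chloride and catalytic DMF convert into 2,4-bis(prop-2-enyloxy)benzoyl chloride F3.
   - The lithium dianion of 5 (LiN(SiMe3)2, 3 equiv, THF, −78 °C) is acylated at carbon by F3 to give 1-[2,4-bis(prop-2-enyloxy)phenyl]-3-[2-hydroxy-4-methoxy-6-(prop-2-enyloxy)phenyl]-2-(3-methylbut-2-enyl)propane-1,3-dione F4, the diketone of a Baker–Venkataraman sequence.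
   - Cyclodehydration in AcOH–NaOAc at 90 °C gives 2-[2,4-bis(prop-2-enyloxy)phenyl]-7-methoxy-3-(3-methylbut-2-enyl)-5-(prop-2-enyloxy)chromen-4-one F5.
   - Pd(PPh3)4 and morpholine in THF then remove all three allyl groups and give 17.

2. Step 4. Dehydration of hemiketal 7 in weak acid may stall; if the acidity is raised to force it, the hemiketal hydroxyl can add to the protonated prenyl alkene and close a cyclic ketal.

   Fallback (from 5, back at 8): the order of bond formation is reversed so that no acid is needed. The phenol of 5 is acylated with ethyl chlorooxoacetate in pyridine at 0 °C to give ethyl 5-methoxy-2-(5-methylhex-4-enoyl)-3-(prop-2-enyloxy)phenyl oxalate F6. Warming in pyridine (60 °C) with excess acid chloride should bring about intramolecular acylation of the ketone α-carbon by the oxalate and dehydration under the acylating conditions (Baker–Ollis ethoxalylation), delivering 8.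

3. Step 7. The lithiated diazo reagent, or the lithium trimethylsilanolate set free, may add to the conjugate positions of the product (C2 of the pyranone or the new alkyne terminus) and erode it by ring opening or enol ether formation.

   Fallback (from 10, back at 11): a two-stage olefination–elimination. Wittig reaction of 10 with the ylide from (chloromethyl)triphenylphosphonium chloride and NaN(SiMe3)2 (THF, −78 °C) gives 2-(2-chloroethenyl)-7-methoxy-3-(3-methylbut-2-enyl)-5-(prop-2-enyloxy)chromen-4-one F7 as an E/Z mixture. Dehydrochlorination with LiN(iPr)2 (2.2 equiv, THF, −78 °C) and protonation of the acetylide give 11.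

**Further compounds**

F1 | step 10 | prop-2-enyl 2,4-bis(prop-2-enyloxy)benzoate | C=CCOC(=O)c1ccc(OCC=C)cc1OCC=C
F2 | step 10 | 2,4-bis(prop-2-enyloxy)benzoic acid | OC(=O)c1ccc(OCC=C)cc1OCC=C
F3 | step 10 | 2,4-bis(prop-2-enyloxy)benzoyl chloride | ClC(=O)c1ccc(OCC=C)cc1OCC=C
F4 | step 10 | 1-[2,4-bis(prop-2-enyloxy)phenyl]-3-[2-hydroxy-4-methoxy-6-(prop-2-enyloxy)phenyl]-2-(3-methylbut-2-enyl)propane-1,3-dione | C=CCOc1cc(OC)cc(O)c1C(=O)C(CC=C(C)C)C(=O)c1ccc(OCC=C)cc1OCC=C
F5 | step 10 | 2-[2,4-bis(prop-2-enyloxy)phenyl]-7-methoxy-3-(3-methylbut-2-enyl)-5-(prop-2-enyloxy)chromen-4-one | COc1cc(OCC=C)c2c(=O)c(CC=C(C)C)c(-c3ccc(OCC=C)cc3OCC=C)oc2c1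
F6 | step 4 | ethyl 5-methoxy-2-(5-methylhex-4-enoyl)-3-(prop-2-enyloxy)phenyl oxalate | CCOC(=O)C(=O)Oc1cc(OC)cc(OCC=C)c1C(=O)CCC=C(C)C
F7 | step 7 | 2-(2-chloroethenyl)-7-methoxy-3-(3-methylbut-2-enyl)-5-(prop-2-enyloxy)chromen-4-one (E/Z mixture) | ClC=Cc1oc2cc(OC)cc(OCC=C)c2c(=O)c1CC=C(C)C
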